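## Retrosynthetic overview

1. Target 13 ⇒ phenol 8 + three molar equivalents of 4-hydroxybenzyl alcohol (9): exhaustive C-benzylation of ring B through a para-quinone methide Friedel–Crafts reaction (8 + 3 × 9 → 13 + 3 H2O). All three open ring B positions react, so there is no regiochemical question.
2. Phenol 8 ⇒ resorcinol 5 + methanol: the key disconnection is the ring B aryl C–OMe bond. The C2v-symmetric resorcinol 5 is desymmetrised by a dehydrative mono-etherification that runs through dione 6 and vinylogous ester 7.
3. Resorcinol 5 ⇒ stilbene 4 (hydrogenated in the same pot) ⇒ Wittig union of aldehyde 1 and phosphonium salt 2.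
4. No ring is formed: ring A, ring B and the three 4-hydroxyphenyl rings are all bought as benzene rings.

Assumption: the target SMILES contains no stereocentre and no stereogenic double bond, so the compound is achiral and "single enantiomer" is read as the single constitution shown.

## Route

Step 1
Reactants: 1 3,5-dihydroxybenzaldehyde; 2 (3-methoxybenzyl)triphenylphosphonium chloride
Product: 4 5-[2-(3-methoxyphenyl)ethenyl]benzene-1,3-diol (E/Z mixture), via phosphorus ylide 3 (not isolated)
Conditions: 2 (1.2 equiv), KOtBu (3.4 equiv in total: 1.25 equiv on 2, 2.1 equiv on 1), THF–DMF 4:1, 0 → 23 °C, 12 h; aq. HCl quench; product extracted into aq. NaOH (Ph3PO stays in the organic layer), then re-acidified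
Reagents that add atoms: none
Why: Wittig olefination in which the semi-stabilised benzylic ylide attacks the aldehyde, whose two phenoxides sit meta to the carbonyl and therefore do not deactivate it by resonance; the E/Z ratio is irrelevant because step 2 saturates the double bond, and no stereocentre is formed.

Step 2
Reactants: 4 5-[2-(3-methoxyphenyl)ethenyl]benzene-1,3-diol (E/Z mixture)
Product: 8 3-methoxy-5-[2-(3-methoxyphenyl)ethyl]phenol, via bibenzyl diol 5 (not isolated), via cyclohexane-1,3-dione 6 (not isolated), via 3-methoxycyclohexenone 7 (not isolated)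
Conditions: (a) H2 (1 atm), 10% Pd/C (zerovalent palladium on carbon, 5 mol% Pd), MeOH–1,4-dioxane 1:3, 23 °C, 2 h; (b) H2 vented to Ar with the hydride-loaded catalyst left in place, TsOH·H2O (10 mol%) added, sealed tube, 130 °C, 16 h
Reagents that add atoms: methanol (CO)
Why: Proposed new method: hydrogen-borrowing dehydrative mono-etherification of a resorcinol, in which (after ordinary alkene hydrogenation to 5) Pd–H left on the catalyst transfers one H2 equivalent to the resorcinol ring to give the stabilised 1,3-dione 6 (the partial reduction that makes dihydroresorcinol), TsOH-catalysed condensation of 6 with methanol forms vinylogous ester 7 whose new ring C–O bond carries the oxygen of methanol, and Pd then dehydrogenates 7 to phenol 8 while passing the hydrogen on to the next molecule of 5, so the net change is ArOH + MeOH → ArOMe + H2O with a single constitutional outcome because 5 is C2v-symmetric; it should stop at the mono-ether because a 1,3-dione can form only one vinylogous ester and a second etherification would require ketalisation of the deactivated vinylogous-ester carbonyl; the closest known reaction types are the Pd/C-catalysed formal cross-coupling of phenols with amines through cyclohexanone intermediates and the dehydrogenative aromatisation of 3-alkoxycyclohexenones; no stereocentre survives (C5 of 7 is transient and racemic).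

Step 3
Reactants: 8 3-methoxy-5-[2-(3-methoxyphenyl)ethyl]phenol; 9 4-(hydroxymethyl)phenol (4-hydroxybenzyl alcohol; three molar equivalents are built into the product, 3.6 equiv charged in all)
Product: 13 2,4,6-tris[(4-hydroxyphenyl)methyl]-3-methoxy-5-[2-(3-methoxyphenyl)ethyl]phenol, via para-quinone methide 10 (not isolated), via mono-benzylated phenol 11 (not isolated), via bis-benzylated phenol 12 (not isolated)
Conditions: 9 (3.6 equiv) in HFIP added by syringe pump over 8 h to 8 and TsOH·H2O (5 mol%) in (CF3)2CHOH (HFIP), 40 °C, then 12 h; argon
Reagents that add atoms: 4-hydroxybenzyl alcohol, the second and third molar equivalents of compound 9 (OCc1ccc(O)cc1.OCc1ccc(O)cc1)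
Why: Threefold dehydrative Friedel–Crafts benzylation (8 + 3 × 9 → 13 + 3 H2O) through the 4-hydroxybenzyl cation / para-quinone methide 10 ionised by HFIP, in which ring B (each free position ortho or para to both oxygens) is far more nucleophilic than ring A or the 4-hydroxyphenyl rings, slow addition of 9 suppresses its self-condensation, and all regioisomeric mono- and bis-adducts converge on the one tris-adduct; no stereocentre is formed.

## Compound list

1 | 3,5-dihydroxybenzaldehyde | O=Cc1cc(O)cc(O)c1 | starting material
2 | (3-methoxybenzyl)triphenylphosphonium chloride | COc1cccc(C[P+](c2ccccc2)(c2ccccc2)c2ccccc2)c1.[Cl-] | starting material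
3 | (3-methoxybenzylidene)triphenylphosphorane (ylide, not isolated) | COc1cccc(C=P(c2ccccc2)(c2ccccc2)c2ccccc2)c1 | intermediate
4 | 5-[2-(3-methoxyphenyl)ethenyl]benzene-1,3-diol (E/Z mixture, geometry deliberately left open) | COc1cccc(C=Cc2cc(O)cc(O)c2)c1 | intermediate
5 | 5-[2-(3-methoxyphenyl)ethyl]benzene-1,3-diol (not isolated) | COc1cccc(CCc2cc(O)cc(O)c2)c1 | intermediate
6 | 5-[2-(3-methoxyphenyl)ethyl]cyclohexane-1,3-dione (not isolated) | COc1cccc(CCC2CC(=O)CC(=O)C2)c1 | intermediate
7 | 3-methoxy-5-[2-(3-methoxyphenyl)ethyl]cyclohex-2-en-1-one (racemic, not isolated) | COC1=CC(=O)CC(CCc2cccc(OC)c2)C1 | intermediate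
8 | 3-methoxy-5-[2-(3-methoxyphenyl)ethyl]phenol | COc1cccc(CCc2cc(O)cc(OC)c2)c1 | intermediate
9 | 4-(hydroxymethyl)phenol (4-hydroxybenzyl alcohol) | OCc1ccc(O)cc1 | starting material
10 | 4-methylidenecyclohexa-2,5-dien-1-one (para-quinone methide, not isolated) | C=C1C=CC(=O)C=C1 | intermediate
11 | 4-[(4-hydroxyphenyl)methyl]-3-methoxy-5-[2-(3-methoxyphenyl)ethyl]phenol (principal mono-adduct, not isolated) | COc1cccc(CCc2cc(O)cc(OC)c2Cc2ccc(O)cc2)c1 | intermediate
12 | 2,4-bis[(4-hydroxyphenyl)methyl]-5-methoxy-3-[2-(3-methoxyphenyl)ethyl]phenol (principal bis-adduct, not isolated) | COc1cccc(CCc2c(Cc3ccc(O)cc3)c(O)cc(OC)c2Cc2ccc(O)cc2)c1 | intermediate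
13 | 2,4,6-tris[(4-hydroxyphenyl)methyl]-3-methoxy-5-[2-(3-methoxyphenyl)ethyl]phenol | COc1cccc(CCc2c(Cc3ccc(O)cc3)c(O)c(Cc3ccc(O)cc3)c(OC)c2Cc2ccc(O)cc2)c1 | target

## Step count and risks

Total step count: 3. Longest linear sequence: 3 (steps 1 → 2 → 3; compounds 1, 2 and 9 are bought).

Steps most likely to fail, in order of risk:

Step 2, the proposed new hydrogen-borrowing mono-etherification. The cycle may stall if the small hydrogen inventory is lost, some ring over-reduction may occur, or some diether may form. The fallback uses known chemistry and sets out from compound 5: stage (a) is run alone, the catalyst is filtered off and 5 is isolated. Diol 5 is then mono-O-methylated by a classical Williamson alkylation (MeI 1.0 equiv, K2CO3 1.1 equiv, acetone, reflux). This is statistical (about 40–45% of the mono-ether), and unreacted 5 is recovered by chromatography and recycled. It comes back to the route at compound 8, and no new compound is made on the way (F0).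

Step 3, the triple benzylation to a hexasubstituted ring. The third, most hindered alkylation may lag behind oligomerisation of 9 or alkylation of ring A. The fallback sets out from compound 8 and replaces Friedel–Crafts chemistry by halogenation and cross-coupling. Exhaustive iodination of ring B (N-iodosuccinimide 3.0 equiv, MeCN, 0 °C) gives 2,4,6-triiodo-3-methoxy-5-[2-(3-methoxyphenyl)ethyl]phenol F1. Separately, commercial 4-(benzyloxy)benzyl chloride is treated with zinc dust and LiCl in THF at 25 °C to give 4-(benzyloxy)benzylzinc chloride F2. A triple Negishi coupling of F1 with F2 (3.6 equiv, slow addition; Pd(OAc)2 / SPhos, THF, 25–50 °C, conditions that tolerate the free phenol) gives 2,4,6-tris{[4-(benzyloxy)phenyl]methyl}-3-methoxy-5-[2-(3-methoxyphenyl)ethyl]phenol F3. Hydrogenolysis of the three benzyl ethers (H2, Pd/C, EtOAc–MeOH, 23 °C) comes back to the route at compound 13.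

Step 1, the Wittig reaction on the unprotected dihydroxy aldehyde. The ylide may be quenched, or the dipotassium salt of 1 may be too insoluble. The fallback sets out from compound 1 and uses a 1,2-addition in place of the olefination. Commercial 3-methoxybenzylmagnesium chloride (3.3 equiv, THF, 0 → 23 °C; two equivalents are consumed by the phenols) gives racemic 5-[1-hydroxy-2-(3-methoxyphenyl)ethyl]benzene-1,3-diol F4. F4 is put through stage (a) of step 2 with the TsOH·H2O present from the start (H2 1 atm, Pd/C, MeOH–1,4-dioxane, 50 °C). Acid-promoted dehydration and hydrogenation (net benzylic C–O hydrogenolysis) then give the bibenzyl, so the fallback comes back to the route at compound 5, which continues into stage (b).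

Further compounds

F0 | step 2 | none | none
F1 | step 3 | 2,4,6-triiodo-3-methoxy-5-[2-(3-methoxyphenyl)ethyl]phenol | COc1cccc(CCc2c(I)c(O)c(I)c(OC)c2I)c1
F2 | step 3 | 4-(benzyloxy)benzylzinc chloride | Cl[Zn]Cc1ccc(OCc2ccccc2)cc1
F3 | step 3 | 2,4,6-tris{[4-(benzyloxy)phenyl]methyl}-3-methoxy-5-[2-(3-methoxyphenyl)ethyl]phenol | COc1cccc(CCc2c(Cc3ccc(OCc4ccccc4)cc3)c(O)c(Cc3ccc(OCc4ccccc4)cc3)c(OC)c2Cc2ccc(OCc3ccccc3)cc2)c1
F4 | step 1 | 5-[1-hydroxy-2-(3-methoxyphenyl)ethyl]benzene-1,3-diol (racemic) | COc1cccc(CC(O)c2cc(O)cc(O)c2)c1
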